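The numbering is C1 (CH–O‑angelate), C2, C3 (CH–O‑epoxy ester), C4 (CMe2), cyclobutane C5–C6–C11–C10, enone C7(=O)–C8=C9(Me). The cage conceals an 11‑membered humulane perimeter, C1–C2–C3–C4–C5–C10–C9–C8–C7–C6–C11, whose cyclobutane bonds C5–C6 and C10–C11 are transannular. Everything rests on closing this perimeter at C9–C10, between the enone β‑carbon and a cyclobutane CH. An intramolecular Heck reaction of an acyclic (Z)‑β‑iodo dienone with the vinyl group on quaternary C4 forms this bond, the carbocycle and the (8Z,5E)‑diene in one operation. The precursor is a linear C15 chain bearing only the anti‑1,3‑diol; a transannular [2+2] photocycloaddition then folds the trienone into the tricycle.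

Key step: step 10

Remark on the chemistry: the esters are taken exactly as drawn, an angelate ((Z)‑2‑methylbut‑2‑enoate) at C1 and a (2S,3R)‑2,3‑dimethyloxirane‑2‑carboxylate (cis methyl groups, the epoxide of a tiglate) at C3.
Remark on descriptors: in the numbering above the core is 1R,3R,5S,6R,10R,11R.

Step 1
Reactants: 1 (2E)-2-methylbut-2-en-1-ol (tiglyl alcohol)
Product: 2 [(2R,3R)-2,3-dimethyloxiran-2-yl]methanol
Conditions: t-BuOOH, Ti(OiPr)4 (cat.), D-(−)-diethyl tartrate, 4 Å MS, CH2Cl2, −20 °C
Reagents that add atoms: tert-butyl hydroperoxide, CC(C)(C)OO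
Why: Katsuki–Sharpless asymmetric epoxidation; with E-allylic alcohols the D-(−)-tartrate ligand should deliver oxygen to the face that gives the (2R,3R)-epoxy alcohol, and the E geometry fixes the cis relation of the two methyl groups.

Step 2
Reactants: 2 [(2R,3R)-2,3-dimethyloxiran-2-yl]methanol
Product: 3 (2S,3R)-2,3-dimethyloxirane-2-carboxylic acid
Conditions: RuCl3 (cat.), NaIO4, MeCN/EtOAc/H2O, 0 → 20 °C
Reagents that add atoms: water, O
Why: Catalytic RuO4 oxidation of the primary alcohol to the acid through the aldehyde hydrate should leave the epoxide and both stereocentres untouched; the C2 descriptor changes from R to S only because CO2H outranks the ring carbon.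

Step 3
Reactants: 4 3,3-dimethylpent-4-en-2-one; 5 ethyl (2E)-3-methyl-4-oxobut-2-enoate
Product: 8 ethyl (2E,4R)-4-hydroxy-3,7,7-trimethyl-6-oxonona-2,8-dienoate, via boron enolate 6 (not isolated), via boron aldolate 7 (not isolated)
Conditions: (−)-Ipc2BCl, Et3N, Et2O, 0 °C; 5, −78 → −20 °C; H2O2, pH 7 buffer, MeOH
Reagents that add atoms: none
Why: Boron-mediated aldol addition of a methyl ketone: 4 can enolise only toward its methyl group (the other α-carbon is quaternary), the diisopinocampheylboron enolate adds 1,2 to the enal, and the (−)-Ipc ligands should direct attack to the Re face of the aldehyde, which sets C1 as R (C4 of the nonadienoate).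

Step 4
Reactants: 8 ethyl (2E,4R)-4-hydroxy-3,7,7-trimethyl-6-oxonona-2,8-dienoate
Product: 9 ethyl (2E,4R,6R)-4,6-dihydroxy-3,7,7-trimethylnona-2,8-dienoate
Conditions: Me4NBH(OAc)3, MeCN/AcOH, −30 °C
Reagents that add atoms: none
Why: Evans–Saksena hydroxyl-directed reduction: the borohydride bound to the C1 oxygen delivers hydride intramolecularly through a chair-like six-membered transition state, which should give the 1,3-anti diol and so set C3 as R, while the enoate and the vinyl group are inert.

Step 5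
Reactants: 9 ethyl (2E,4R,6R)-4,6-dihydroxy-3,7,7-trimethylnona-2,8-dienoate
Product: 10 ethyl (2E,4R,6R)-4-[(tert-butyldimethylsilyl)oxy]-6-hydroxy-3,7,7-trimethylnona-2,8-dienoate
Conditions: TBSCl, imidazole, DMF, 0 °C
Reagents that add atoms: tert-butyldimethylsilyl chloride, CC(C)(C)[Si](C)(C)Cl
Why: Silyl ether formation that should be selective for the allylic C1 hydroxyl, because the C3 hydroxyl is shielded by the adjacent quaternary C4.

Step 6
Reactants: 10 ethyl (2E,4R,6R)-4-[(tert-butyldimethylsilyl)oxy]-6-hydroxy-3,7,7-trimethylnona-2,8-dienoate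
Product: 11 ethyl (2E,4R,6R)-4-[(tert-butyldimethylsilyl)oxy]-3,7,7-trimethyl-6-[(triethylsilyl)oxy]nona-2,8-dienoate
Conditions: TESOTf, 2,6-lutidine, CH2Cl2, −78 → 0 °C
Reagents that add atoms: triethylsilyl trifluoromethanesulfonate, CC[Si](CC)(CC)OS(=O)(=O)C(F)(F)F
Why: Silylation with the more reactive silyl triflate should cap the hindered C3 hydroxyl (which would otherwise add to C11 in an oxa-Michael sense later) and gives two silyl ethers of different acid lability.

Step 7
Reactants: 11 ethyl (2E,4R,6R)-4-[(tert-butyldimethylsilyl)oxy]-3,7,7-trimethyl-6-[(triethylsilyl)oxy]nona-2,8-dienoate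
Product: 12 (2E,4R,6R)-4-[(tert-butyldimethylsilyl)oxy]-N-methoxy-N,3,7,7-tetramethyl-6-[(triethylsilyl)oxy]nona-2,8-dienamide
Conditions: MeNHOMe·HCl, i-PrMgCl, THF, −20 → 0 °C
Reagents that add atoms: N,O-dimethylhydroxylamine hydrochloride, CNOC.Cl
Why: Weinreb amide formation by aminolysis of the ester with the magnesium amide; the hard nucleophile should attack the carbonyl of the β,β-disubstituted enoate without conjugate addition, and both silyl ethers are stable to it.

Step 8
Reactants: 12 (2E,4R,6R)-4-[(tert-butyldimethylsilyl)oxy]-N-methoxy-N,3,7,7-tetramethyl-6-[(triethylsilyl)oxy]nona-2,8-dienamide; 13 prop-1-yn-1-ylmagnesium bromide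
Product: 14 (5E,7R,9R)-7-[(tert-butyldimethylsilyl)oxy]-6,10,10-trimethyl-9-[(triethylsilyl)oxy]dodeca-5,11-dien-2-yn-4-one
Conditions: THF, 0 °C; inverse quench into cold aq. NaHSO4
Reagents that add atoms: none
Why: Weinreb ketone synthesis: the chelated tetrahedral intermediate prevents over-addition, and the acidic inverse quench should keep the liberated N,O-dimethylhydroxylamine from adding to the ynone.

Step 9
Reactants: 14 (5E,7R,9R)-7-[(tert-butyldimethylsilyl)oxy]-6,10,10-trimethyl-9-[(triethylsilyl)oxy]dodeca-5,11-dien-2-yn-4-one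
Product: 15 (2Z,5E,7R,9R)-7-[(tert-butyldimethylsilyl)oxy]-2-iodo-6,10,10-trimethyl-9-[(triethylsilyl)oxy]dodeca-2,5,11-trien-4-one
Conditions: LiI, AcOH (3 equiv), MeCN, 20 °C, dark
Reagents that add atoms: lithium iodide, [Li+].[I-]
Why: Conjugate hydroiodination of the ynone: iodide adds to C9, the alkyne β-carbon (the enone β-carbon C11 is fully substituted and less electrophilic), and protonation of the allenolate anti to iodine should give the (Z)-β-iodoenone, in which iodine is cis to C7.

Step 10
Reactants: 15 (2Z,5E,7R,9R)-7-[(tert-butyldimethylsilyl)oxy]-2-iodo-6,10,10-trimethyl-9-[(triethylsilyl)oxy]dodeca-2,5,11-trien-4-one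
Product: 16 (2Z,4E,7R,9R,10E)-9-[(tert-butyldimethylsilyl)oxy]-3,6,6,10-tetramethyl-7-[(triethylsilyl)oxy]cycloundeca-2,4,10-trien-1-one
Conditions: Pd(OAc)2 (0.3 equiv), Bu4NCl, NaHCO3, DMF, 60 °C, slow addition (final 0.002 M), dark
Reagents that add atoms: none
Why: Zerovalent palladium formed in situ from Pd(OAc)2 inserts into the C9–I bond of the (Z)-β-iodoenone with retention, the alkenylpalladium species adds syn across the terminal vinyl group with C9 bonding to the unsubstituted carbon C10, and syn β-hydride elimination, possible only from C10 because C4 is quaternary, releases the (5E)-alkene and regenerates the catalyst. The closest known reaction type is the intramolecular Heck macrocyclisation of alkenyl iodides onto terminal alkenes in the endo mode. The one ring closed is the 11-membered carbocycle C1–C2–C3–C4–C5–C10–C9–C8–C7–C6–C11, by 11-endo-trig closure. No stereocentre is formed; the Z geometry at C8=C9 is carried over from 15 and the E geometry at C5=C10 follows from syn insertion and syn elimination. The step needs attack at the terminal alkene carbon, which the neopentyl-type C5 secures, chemoselectivity over the trisubstituted C6=C11 alkene, which is too hindered to insert, and cyclisation over oligomerisation, which high dilution, the U-turn of the (Z)-enone and the gem-dimethyl group at C4 should favour.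

Step 11
Reactants: 16 (2Z,4E,7R,9R,10E)-9-[(tert-butyldimethylsilyl)oxy]-3,6,6,10-tetramethyl-7-[(triethylsilyl)oxy]cycloundeca-2,4,10-trien-1-one
Product: 17 tricyclic enone bis(silyl ether): the target core (1R,3R,5S,6R,10R,11R) with OTBS at C1 and OTES at C3
Conditions: thioxanthen-9-one (10 mol %), 405 nm LEDs, degassed MeCN (0.005 M), 20 °C
Reagents that add atoms: none
Why: Triplet-sensitised transannular enone–alkene [2+2] photocycloaddition: the dienone triplet should bond C5 to C6 first (six-membered ring between the two unhindered CH termini, leaving a tertiary radical at C11 and an oxapentadienyl radical at C10) and then close C10–C11; the two crossing bridges allow only one relative configuration of C5, C6, C10 and C11, and its sense relative to C1 and C3 should follow from allylic 1,2-strain at C1 (C1–H eclipsing the C11 methyl, the silyloxy group on the outer face, C2 on the inner face that receives C5=C10), while a sensitiser whose triplet energy lies between those of the dienone and the product enone spares the product from a 1,3-acyl shift.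

Step 12
Reactants: 17 tricyclic enone bis(silyl ether) (C1–OTBS, C3–OTES)
Product: 18 tricyclic C3 alcohol: the target core (1R,3R,5S,6R,10R,11R) with OTBS at C1 and free OH at C3
Conditions: PPTS, MeOH/CH2Cl2, 0 °C
Reagents that add atoms: none
Why: Acid-catalysed methanolysis of the triethylsilyl ether, which is far more labile than the tert-butyldimethylsilyl ether, should free only the C3 hydroxyl.

Step 13
Reactants: 18 tricyclic C3 alcohol (C1–OTBS); 3 (2S,3R)-2,3-dimethyloxirane-2-carboxylic acid
Product: 20 tricyclic C3 (2S,3R)-2,3-dimethyloxirane-2-carboxylate with OTBS at C1, via mixed anhydride 19 (not isolated)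
Conditions: 3, 2,4,6-trichlorobenzoyl chloride, Et3N, THF; then 18, DMAP, toluene, 40 °C
Reagents that add atoms: none
Why: Yamaguchi esterification: the mixed anhydride is attacked at the oxirane carbonyl (the aroyl carbonyl is blocked by two ortho chlorines) and the acid has no α-hydrogen, so the epoxide stereocentres are not at risk; as 3 is enantiopure, any minor enantiomer carried from step 3 becomes a separable diastereomer here.

Step 14
Reactants: 20 tricyclic C3 epoxy ester (C1–OTBS)
Product: 21 tricyclic C1 alcohol bearing the C3 (2S,3R)-2,3-dimethyloxirane-2-carboxylate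
Conditions: HF·pyridine, pyridine, THF, 0 → 25 °C
Reagents that add atoms: none
Why: Fluoride-driven cleavage of the silyl ether under buffered conditions that the electron-poor glycidic ester epoxide and the enone should tolerate.

Step 15
Reactants: 21 tricyclic C1 alcohol bearing the C3 epoxy ester; 22 angelic acid ((2Z)-2-methylbut-2-enoic acid)
Product: 24 target CNP0149458.1, via mixed anhydride 23 (not isolated)
Conditions: 22, 2,4,6-trichlorobenzoyl chloride, Et3N, toluene, 25 °C; then 21, 80 °C (no DMAP)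
Reagents that add atoms: none
Why: Yamaguchi-type acylation with the preformed angelic mixed anhydride in the absence of a nucleophilic catalyst, conditions under which the Z-configured acyl group should be transferred without isomerisation to the E (tigloyl) isomer.

Compound list
1 | (2E)-2-methylbut-2-en-1-ol (tiglyl alcohol) | C/C=C(\C)CO | starting material
2 | [(2R,3R)-2,3-dimethyloxiran-2-yl]methanol | OC[C@@]1(C)O[C@@H]1C | intermediate
3 | (2S,3R)-2,3-dimethyloxirane-2-carboxylic acid | OC(=O)[C@@]1(C)O[C@@H]1C | intermediate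
4 | 3,3-dimethylpent-4-en-2-one | CC(=O)C(C)(C)C=C | starting material
5 | ethyl (2E)-3-methyl-4-oxobut-2-enoate | CCOC(=O)/C=C(\C)C=O | starting material
6 | diisopinocampheylboron enolate of 4 (Ipc groups of (−)-Ipc2BCl) | C=C(OB([C@@H]1C[C@@H]2C[C@H]([C@H]1C)C2(C)C)[C@@H]1C[C@@H]2C[C@H]([C@H]1C)C2(C)C)C(C)(C)C=C | intermediate (not isolated)
7 | diisopinocampheylboron aldolate of 8 | CCOC(=O)/C=C(\C)[C@H](OB([C@@H]1C[C@@H]2C[C@H]([C@H]1C)C2(C)C)[C@@H]1C[C@@H]2C[C@H]([C@H]1C)C2(C)C)CC(=O)C(C)(C)C=C | intermediate (not isolated)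
8 | ethyl (2E,4R)-4-hydroxy-3,7,7-trimethyl-6-oxonona-2,8-dienoate | CCOC(=O)/C=C(\C)[C@H](O)CC(=O)C(C)(C)C=C | intermediate
9 | ethyl (2E,4R,6R)-4,6-dihydroxy-3,7,7-trimethylnona-2,8-dienoate | CCOC(=O)/C=C(\C)[C@H](O)C[C@@H](O)C(C)(C)C=C | intermediate
10 | ethyl (2E,4R,6R)-4-[(tert-butyldimethylsilyl)oxy]-6-hydroxy-3,7,7-trimethylnona-2,8-dienoate | CCOC(=O)/C=C(\C)[C@H](O[Si](C)(C)C(C)(C)C)C[C@@H](O)C(C)(C)C=C | intermediate
11 | ethyl (2E,4R,6R)-4-[(tert-butyldimethylsilyl)oxy]-3,7,7-trimethyl-6-[(triethylsilyl)oxy]nona-2,8-dienoate | CCOC(=O)/C=C(\C)[C@H](O[Si](C)(C)C(C)(C)C)C[C@@H](O[Si](CC)(CC)CC)C(C)(C)C=C | intermediate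
12 | (2E,4R,6R)-4-[(tert-butyldimethylsilyl)oxy]-N-methoxy-N,3,7,7-tetramethyl-6-[(triethylsilyl)oxy]nona-2,8-dienamide | CON(C)C(=O)/C=C(\C)[C@H](O[Si](C)(C)C(C)(C)C)C[C@@H](O[Si](CC)(CC)CC)C(C)(C)C=C | intermediate
13 | prop-1-yn-1-ylmagnesium bromide | CC#C[Mg]Br | starting material
14 | (5E,7R,9R)-7-[(tert-butyldimethylsilyl)oxy]-6,10,10-trimethyl-9-[(triethylsilyl)oxy]dodeca-5,11-dien-2-yn-4-one | CC#CC(=O)/C=C(\C)[C@H](O[Si](C)(C)C(C)(C)C)C[C@@H](O[Si](CC)(CC)CC)C(C)(C)C=C | intermediate
15 | (2Z,5E,7R,9R)-7-[(tert-butyldimethylsilyl)oxy]-2-iodo-6,10,10-trimethyl-9-[(triethylsilyl)oxy]dodeca-2,5,11-trien-4-one | C/C(I)=C/C(=O)/C=C(\C)[C@H](O[Si](C)(C)C(C)(C)C)C[C@@H](O[Si](CC)(CC)CC)C(C)(C)C=C | intermediate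
16 | (2Z,4E,7R,9R,10E)-9-[(tert-butyldimethylsilyl)oxy]-3,6,6,10-tetramethyl-7-[(triethylsilyl)oxy]cycloundeca-2,4,10-trien-1-one | C1[C@@H](O[Si](CC)(CC)CC)C(C)(C)/C=C/C(C)=C\C(=O)/C=C(\C)[C@@H]1O[Si](C)(C)C(C)(C)C | intermediate
17 | tricyclic enone (1R,3R,5S,6R,10R,11R) with OTBS at C1 and OTES at C3 | CC(C)(C)[Si](C)(C)O[C@@H]1C[C@@H](O[Si](CC)(CC)CC)C(C)(C)[C@@H]2[C@H]3C(=O)C=C(C)[C@@H]2[C@]31C | intermediate
18 | tricyclic enone (1R,3R,5S,6R,10R,11R) with OTBS at C1 and OH at C3 | CC(C)(C)[Si](C)(C)O[C@@H]1C[C@@H](O)C(C)(C)[C@@H]2[C@H]3C(=O)C=C(C)[C@@H]2[C@]31C | intermediate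
19 | (2S,3R)-2,3-dimethyloxirane-2-carboxylic 2,4,6-trichlorobenzoic anhydride | O=C(OC(=O)[C@@]1(C)O[C@@H]1C)c1c(Cl)cc(Cl)cc1Cl | intermediate (not isolated)
20 | tricyclic enone with OTBS at C1 and the (2S,3R)-2,3-dimethyloxirane-2-carboxylate at C3 | CC(C)(C)[Si](C)(C)O[C@@H]1C[C@@H](OC(=O)[C@@]2(C)O[C@@H]2C)C(C)(C)[C@@H]2[C@H]3C(=O)C=C(C)[C@@H]2[C@]31C | intermediate
21 | tricyclic enone with OH at C1 and the (2S,3R)-2,3-dimethyloxirane-2-carboxylate at C3 | O[C@@H]1C[C@@H](OC(=O)[C@@]2(C)O[C@@H]2C)C(C)(C)[C@@H]2[C@H]3C(=O)C=C(C)[C@@H]2[C@]31C | intermediate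
22 | angelic acid, (2Z)-2-methylbut-2-enoic acid | C/C=C(/C)C(=O)O | starting material
23 | (2Z)-2-methylbut-2-enoic 2,4,6-trichlorobenzoic anhydride | C/C=C(/C)C(=O)OC(=O)c1c(Cl)cc(Cl)cc1Cl | intermediate (not isolated)
24 | CNP0149458.1: C1 angelate, C3 (2S,3R)-2,3-dimethyloxirane-2-carboxylate of the tricyclic enone (1R,3R,5S,6R,10R,11R) | C/C=C(/C)C(=O)O[C@@H]1C[C@@H](OC(=O)[C@@]2(C)O[C@@H]2C)C(C)(C)[C@@H]2[C@H]3C(=O)C=C(C)[C@@H]2[C@]31C | target

Total step count: 15. Longest linear sequence: 13 steps (steps 3 to 15, from 4 and 5 to 24); steps 1 and 2 make the side-chain acid 3.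

Steps most likely to fail

Step 10 (Heck macrocyclisation). The slow 11-endo insertion may lose to intermolecular Heck coupling (oligomers) and to reductive loss of the iodide. The fallback sets out from 12 and returns at 16, and makes the same C9–C10 bond by an intramolecular Stille coupling. The terminal vinyl group of 12 would be cleaved (OsO4 cat., NMO; then NaIO4; the electron-poor trisubstituted enamide alkene should not react) to the aldehyde (2E,4R,6R)-4-[(tert-butyldimethylsilyl)oxy]-N-methoxy-N,3,7,7-tetramethyl-8-oxo-6-[(triethylsilyl)oxy]oct-2-enamide F1. A chromium-mediated Takai-type olefination (CrCl2, Bu3SnCHBr2, LiI, DMF/THF) should give the (E)-vinylstannane Weinreb amide F2. Addition of 13 as in step 8 would give the stannyl ynone F3, and hydroiodination as in step 9 the stannyl (Z)-β-iodoenone F4. Pd2(dba)3/AsPh3 in DMF at high dilution should then couple C9–I with C10–Sn with retention at both alkenes to give 16.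

Step 11 (transannular [2+2]). The biradical may close in the parallel sense (C6–C10 and C5–C11), may add on the other face of C6=C11, or may only isomerise the alkenes. The fallback sets out from 16 and returns at 17, and takes the carbonyl out of conjugation so that radical stability alone decides the first bond. 1,2-Reduction of 16 (NaBH4, CeCl3·7H2O, MeOH, −78 °C) should give the macrocyclic trienol F5 (C7 epimers). Triplet sensitisation (thioxanthen-9-one, 405 nm) of its isolated C8=C9–C10=C5 diene should bond the diene terminus C5 to the unsubstituted alkene carbon C6 (tertiary radical at C11) and then close C10–C11, to give the tricyclic allylic alcohol F6. Dess–Martin oxidation would return the enone 17.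

Step 15 (angeloylation). The Z acyl donor may isomerise to the E (tigloyl) isomer during activation, and the hindered C1 hydroxyl may acylate sluggishly. The fallback sets out from 21 and returns at 24, and builds the Z alkene on the ester. 21 would be acylated with 2-[bis(2,2,2-trifluoroethoxy)phosphoryl]propanoic acid (DCC, DMAP) to the C1 phosphonopropanoate F7 (epimers at the phosphonate carbon). A Still–Gennari olefination (KHMDS, 18-crown-6, THF, −78 °C; acetaldehyde) should then give the (Z)-2-methylbut-2-enoate 24.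

Further compounds
F1 | step 10 | (2E,4R,6R)-4-[(tert-butyldimethylsilyl)oxy]-N-methoxy-N,3,7,7-tetramethyl-8-oxo-6-[(triethylsilyl)oxy]oct-2-enamide | CON(C)C(=O)/C=C(\C)[C@H](O[Si](C)(C)C(C)(C)C)C[C@@H](O[Si](CC)(CC)CC)C(C)(C)C=O
F2 | step 10 | (2E,4R,6R,8E)-4-[(tert-butyldimethylsilyl)oxy]-N-methoxy-N,3,7,7-tetramethyl-9-(tributylstannyl)-6-[(triethylsilyl)oxy]nona-2,8-dienamide | CON(C)C(=O)/C=C(\C)[C@H](O[Si](C)(C)C(C)(C)C)C[C@@H](O[Si](CC)(CC)CC)C(C)(C)/C=C/[Sn](CCCC)(CCCC)CCCC
F3 | step 10 | (5E,7R,9R,11E)-7-[(tert-butyldimethylsilyl)oxy]-6,10,10-trimethyl-12-(tributylstannyl)-9-[(triethylsilyl)oxy]dodeca-5,11-dien-2-yn-4-one | CC#CC(=O)/C=C(\C)[C@H](O[Si](C)(C)C(C)(C)C)C[C@@H](O[Si](CC)(CC)CC)C(C)(C)/C=C/[Sn](CCCC)(CCCC)CCCC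
F4 | step 10 | (2Z,5E,7R,9R,11E)-7-[(tert-butyldimethylsilyl)oxy]-2-iodo-6,10,10-trimethyl-12-(tributylstannyl)-9-[(triethylsilyl)oxy]dodeca-2,5,11-trien-4-one | C/C(I)=C/C(=O)/C=C(\C)[C@H](O[Si](C)(C)C(C)(C)C)C[C@@H](O[Si](CC)(CC)CC)C(C)(C)/C=C/[Sn](CCCC)(CCCC)CCCC
F5 | step 11 | (2Z,4E,7R,9R,10E)-9-[(tert-butyldimethylsilyl)oxy]-3,6,6,10-tetramethyl-7-[(triethylsilyl)oxy]cycloundeca-2,4,10-trien-1-ol (C1 epimers) | C1[C@@H](O[Si](CC)(CC)CC)C(C)(C)/C=C/C(C)=C\C(O)/C=C(\C)[C@@H]1O[Si](C)(C)C(C)(C)C
F6 | step 11 | tricyclic allylic alcohol: 17 with C7 as CH(OH) (C7 epimers) | CC(C)(C)[Si](C)(C)O[C@@H]1C[C@@H](O[Si](CC)(CC)CC)C(C)(C)[C@@H]2[C@H]3C(O)C=C(C)[C@@H]2[C@]31C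
F7 | step 15 | C1 2-[bis(2,2,2-trifluoroethoxy)phosphoryl]propanoate of 21 (epimers at the phosphonate carbon) | CC(C(=O)O[C@@H]1C[C@@H](OC(=O)[C@@]2(C)O[C@@H]2C)C(C)(C)[C@@H]2[C@H]3C(=O)C=C(C)[C@@H]2[C@]31C)P(=O)(OCC(F)(F)F)OCC(F)(F)F
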